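**Assumption:** the target SMILES describes a meso compound (2R,3R,4S,5S; mirror plane through the ring O and the C3–C4 midpoint), so it is achiral and only the relative configuration has to be controlled.

## Retrosynthetic overview

1. The tetrahydrofuran is opened by removing the ring oxygen: formal O-atom insertion (4→5 ring expansion) into the bis-benzylic C–C bond of the meso syn head-to-head cyclobutane dimer of isoliquiritigenin.
2. The cyclobutane carries the cis-diaroyl unit (C3/C4 of the target); it comes from a template-directed [2+2] photodimerization of (E)-isoliquiritigenin.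
3. Isoliquiritigenin comes from a Claisen–Schmidt condensation of 2,4-dihydroxyacetophenone with 4-hydroxybenzaldehyde.
4. The ketone comes from resorcinol and acetic acid; the aldehyde from p-cresol by aerobic oxidation.
5. Ring order: cyclobutane first, then the oxolane by ring expansion; no protecting groups.

## Route

Step 1
Reactants: 1 resorcinol; 2 acetic acid
Product: 3 1-(2,4-dihydroxyphenyl)ethan-1-one
Conditions: ZnCl2 (1.5 equiv), AcOH, 140–150 °C; then dilute HCl
Reagents that add atoms: none
Why: Nencki-type Friedel–Crafts C-acylation of resorcinol occurs at C4, para to one OH and ortho to the other, giving the chelated 2,4-dihydroxyaryl ketone.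

Step 2
Reactants: 4 p-cresol
Product: 5 4-hydroxybenzaldehyde
Conditions: Co(OAc)2·4H2O (1 mol%), NaOH (3 equiv), MeOH, O2 (1 atm), 60 °C; then aq. HCl
Reagents that add atoms: dioxygen, O=O
Why: Base-mediated cobalt-catalysed aerobic benzylic oxidation of a p-alkylphenolate via its quinone methide and methanol adduct stops at the aldehyde because the product phenolate is deactivated.

Step 3
Reactants: 3 1-(2,4-dihydroxyphenyl)ethan-1-one; 5 4-hydroxybenzaldehyde
Product: 6 (E)-1-(2,4-dihydroxyphenyl)-3-(4-hydroxyphenyl)prop-2-en-1-one (isoliquiritigenin)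
Conditions: KOH (60% aq.), EtOH, 0 °C to rt, 48 h; then cold 2 M HCl to pH 3
Reagents that add atoms: none
Why: Claisen–Schmidt aldol condensation of the polyphenolate partners with E1cB dehydration gives the thermodynamic E-enone; cold acidification avoids flavanone closure.

Step 4
Reactants: 6 isoliquiritigenin (two molecules)
Product: 7 meso-[(1R,2S,3R,4S)-3,4-bis(4-hydroxyphenyl)cyclobutane-1,2-diyl]bis[(2,4-dihydroxyphenyl)methanone] (r-1,c-2,t-3,t-4: aroyls cis, aryls cis, each aryl trans to its neighbouring aroyl)
Conditions: γ-cyclodextrin (0.5 equiv), H2O, 2:1 inclusion complex as a thin solid film, hν 365 nm, rt; EtOAc extraction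
Reagents that add atoms: none
Why: Template-directed [2+2] photodimerization in which the host holds two molecules with their 4-hydroxyphenyl rings stacked parallel and head-to-head, so suprafacial union of two E-alkenes sets all four stereocentres as the syn head-to-head (β-truxinic-type) dimer.

Step 5
Reactants: 7 meso syn head-to-head cyclobutane
Product: 10 [(2R,3R,4S,5S)-2,5-bis(4-hydroxyphenyl)oxolane-3,4-diyl]bis[(2,4-dihydroxyphenyl)methanone], via ring-opened bis(quinone methide) 8 (not isolated), via hydroxy quinone methide 9 (not isolated)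
Conditions: 9-mesityl-10-methylacridinium perchlorate (5 mol%), Co(dmgH)2(py)Cl (5 mol%), MeCN/H2O 9:1, 450 nm LED, N2, rt, stopped at about 80% conversion
Reagents that add atoms: water, O
Why: Proposed new method: acceptorless dehydrogenative oxygen insertion into a cyclobutane σ-bond, in which photo-oxidation (PCET) of a 4-hydroxyphenyl group gives a phenoxyl radical whose strain-driven β-scission cleaves the bis-benzylic C–C bond, cobalt oxidizes the resulting 4-hydroxybenzyl radical to give 8 and later releases H2, water adds 1,6 to give 9, and 5-exo oxa-1,6-addition closes the oxolane; the cis-diaroyl centres C3/C4 are carried over untouched in a base-free medium and the reversible oxa-1,6-additions place each aryl trans to its neighbouring aroyl (2,5-cis), while the chelated acyl-resorcinol rings are harder to oxidize and have no fragmentation channel; the closest known reaction types are photoinduced electron-transfer ring-opening oxygenation of 1,2-diarylcyclobutanes to 1,2-dioxanes and acridinium/cobaloxime dehydrogenative addition of water to styrene radical cations.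

## Compound list

1 | resorcinol | Oc1cccc(O)c1 | starting material
2 | acetic acid | CC(=O)O | starting material
3 | 1-(2,4-dihydroxyphenyl)ethan-1-one | CC(=O)c1ccc(O)cc1O | intermediate
4 | p-cresol | Cc1ccc(O)cc1 | starting material
5 | 4-hydroxybenzaldehyde | O=Cc1ccc(O)cc1 | intermediate
6 | isoliquiritigenin, (E)-1-(2,4-dihydroxyphenyl)-3-(4-hydroxyphenyl)prop-2-en-1-one | O=C(/C=C/c1ccc(O)cc1)c1ccc(O)cc1O | intermediate
7 | meso-[(1R,2S,3R,4S)-3,4-bis(4-hydroxyphenyl)cyclobutane-1,2-diyl]bis[(2,4-dihydroxyphenyl)methanone] | O=C(c1ccc(O)cc1O)[C@@H]1[C@H](C(=O)c2ccc(O)cc2O)[C@@H](c2ccc(O)cc2)[C@H]1c1ccc(O)cc1 | intermediate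
8 | meso-(2R,3S)-1,4-bis(2,4-dihydroxyphenyl)-2,3-bis[(4-oxocyclohexa-2,5-dien-1-ylidene)methyl]butane-1,4-dione | O=C1C=CC(=C[C@@H](C(=O)c2ccc(O)cc2O)[C@@H](C(=O)c2ccc(O)cc2O)C=C2C=CC(=O)C=C2)C=C1 | intermediate (not isolated)
9 | 1,4-bis(2,4-dihydroxyphenyl)-2-[hydroxy(4-hydroxyphenyl)methyl]-3-[(4-oxocyclohexa-2,5-dien-1-ylidene)methyl]butane-1,4-dione, backbone centres as in 8, carbinol carbon configured as C2 of 10 | O[C@@H](c1ccc(O)cc1)[C@H](C(=O)c1ccc(O)cc1O)[C@H](C(=O)c1ccc(O)cc1O)C=C1C=CC(=O)C=C1 | intermediate (not isolated)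
10 | [(2R,3R,4S,5S)-2,5-bis(4-hydroxyphenyl)oxolane-3,4-diyl]bis[(2,4-dihydroxyphenyl)methanone] (CNP0237262.1) | O=C(c1ccc(O)cc1O)[C@@H]1[C@H](C(=O)c2ccc(O)cc2O)[C@@H](c2ccc(O)cc2)O[C@H]1c1ccc(O)cc1 | target

## Summary

Total step count: 5. Longest linear sequence: 4 (steps 1, 3, 4, 5).

## Steps most likely to fail

**Step 5 (proposed new oxygen insertion).** Risks are over-oxidation of the product phenols, phenoxyl coupling, and tautomerization of 8 to the bis-chalcone diene, which would erase the C3/C4 configuration.

**Step 4 (syn head-to-head photodimerization).** Risks are head-to-tail or anti dimers, E/Z isomerization, and photocyclization of the 2'-hydroxychalcone to the flavanone. The fallback replaces the host by a covalent template, sets out from 3 (with 5) and comes back at 7. Selective 4-O-alkylation of two molecules of 3 with 1,8-bis(bromomethyl)naphthalene (K2CO3, acetone) gives the tethered bis-acetophenone F1. Double Claisen–Schmidt condensation with 5 (KOH, EtOH) gives the tethered bis-chalcone F2. Irradiation in dilute solution (365 nm) gives the tethered cyclobutane F3 by intramolecular [2+2]; the peri-tether enforces head-to-head syn stacking. Hydrogenolysis (H2, Pd/C, EtOAc) cleaves the naphthylmethyl ethers to give 7.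

**Step 3 (unprotected Claisen–Schmidt).** Risks are low conversion of the polyphenolates and flavanone formation on work-up. The fallback sets out from 3 and 5 and comes back at 6. MOMCl with iPr2NEt converts 3 into the 4-O-MOM ketone F4 and 5 into the MOM-protected aldehyde F5. Condensation (KOH, EtOH, rt) gives the bis-MOM chalcone F6. HCl in MeOH (50 °C) removes both MOM groups to give 6.

## Further compounds

F1 | step 4 | 1,8-bis[(4-acetyl-3-hydroxyphenoxy)methyl]naphthalene | CC(=O)c1ccc(OCc2cccc3cccc(COc4ccc(C(C)=O)c(O)c4)c23)cc1O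
F2 | step 4 | 1,8-bis({3-hydroxy-4-[(E)-3-(4-hydroxyphenyl)prop-2-enoyl]phenoxy}methyl)naphthalene | O=C(/C=C/c1ccc(O)cc1)c1ccc(OCc2cccc3cccc(COc4ccc(C(=O)/C=C/c5ccc(O)cc5)c(O)c4)c23)cc1O
F3 | step 4 | 7 with its two 4-hydroxybenzoyl oxygens bridged by a naphthalene-1,8-diyldimethylene tether | O=C1c2ccc(cc2O)OCc2cccc3cccc(c23)COc2ccc(c(O)c2)C(=O)[C@H]2[C@@H]1[C@H](c1ccc(O)cc1)[C@@H]2c1ccc(O)cc1
F4 | step 3 | 1-[2-hydroxy-4-(methoxymethoxy)phenyl]ethan-1-one | CC(=O)c1ccc(OCOC)cc1O
F5 | step 3 | 4-(methoxymethoxy)benzaldehyde | O=Cc1ccc(OCOC)cc1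
F6 | step 3 | (E)-1-[2-hydroxy-4-(methoxymethoxy)phenyl]-3-[4-(methoxymethoxy)phenyl]prop-2-en-1-one | O=C(/C=C/c1ccc(OCOC)cc1)c1ccc(OCOC)cc1O
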